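**Plan** (isochromene numbering of the core: O2, C1, C3, C4, C4a, C5, C6, C7, C8, C8a)

- Retrosynthesis: the tert-butyl ester of the acrylic acid is cut first, then the pyran at O2–C3 (enolised C1 aldehyde plus a C3≡C4 alkyne), then the C1 aldehyde is traced back to CH2NO2. The carbocycle is finally cut at C6–C7 and C8–C8a.
- These two cuts work because C6(=O)–C7(OH)(CH3)–C8H(CO2R) is the acyloin of an acetoacetate (C7 its ketone, C8 its α-carbon). The enol-ether carbon C1 is an aldehyde that can be carried as a nitro group, which turns C8a into a Michael acceptor, while C6 is an aldehyde open to carbene (acyl anion) catalysis.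
- Forward: three fragments are made, namely acetoacetate 8 of the side-chain alcohol, enyne ester 12 and nitro dienal 23 (from a 1,1-dibromoalkene by two stereospecific couplings). A one-pot Michael addition/crossed benzoin closes the carbocycle; the pyran ring is closed last.
- Stereochemistry: C4 of the alcohol comes from (S)-1-bromo-2-methylbutane (chiral pool), C2 from a lipase resolution. C8a is set by a chiral thiourea as a temporary stereocentre; it relays to C7 and C8 (C8 through an epimerising keto ester) and is erased when C8a becomes sp2 in the pyran.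

Key step: step 12

Assumption 1: 2,2-dimethoxyacetaldehyde, sold as an aqueous solution, is extracted into CH2Cl2 and dried before step 6.
Assumption 2: the (1R,2R) antipode of the thiourea in step 12 is taken to deliver (R) at the new CH(CH2NO2) carbon; if the facial sense with this dienyl nitroalkene is the opposite, the (1S,2S) catalyst is used.

**Route**

Step 1
Reactants: 1 (S)-1-bromo-2-methylbutane; 2 acetaldehyde
Product: 4 (4S)-4-methylhexan-2-ol (both C2 epimers), via Grignard reagent 3 (not isolated)
Conditions: Mg, THF, rt to 40 °C; then 2, −78 → 0 °C; aq. HCl work-up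
Reagents that add atoms: none
Why: Grignard addition to an aldehyde: the primary alkylmagnesium bromide 3 should add to 2 without touching the stereocentre β to magnesium, while the new carbinol centre forms without control and is sorted in step 2.

Step 2
Reactants: 4 (4S)-4-methylhexan-2-ol (both C2 epimers)
Product: 5 (2S,4S)-4-methylhexan-2-ol (the epimer left unacylated)
Conditions: Novozym 435 (immobilised Candida antarctica lipase B), vinyl acetate (0.6 equiv), hexane, 30 °C; chromatography
Reagents that add atoms: none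
Why: Lipase-catalysed transesterification (kinetic resolution of epimers): the enzyme should acylate the (2R)-configured methyl carbinol much faster, so that the (2S,4S)-alcohol stays behind and is separated from the (2R,4S)-acetate.

Step 3
Reactants: 5 (2S,4S)-4-methylhexan-2-ol; 6 2,2,6-trimethyl-4H-1,3-dioxin-4-one
Product: 8 (2S,4S)-4-methylhexan-2-yl 3-oxobutanoate, via acetylketene 7 (not isolated)
Conditions: toluene, 110 °C, acetone distilled off
Reagents that add atoms: none
Why: Acetoacetylation through a retro-hetero-Diels–Alder reaction: 6 should lose acetone on heating to give acetylketene 7, which the secondary alcohol traps as the β-keto ester without affecting either stereocentre.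

Step 4
Reactants: 9 3-(trimethylsilyl)prop-2-ynal; 10 tert-butyl 2-(triphenyl-λ5-phosphanylidene)acetate
Product: 11 tert-butyl (E)-5-(trimethylsilyl)pent-2-en-4-ynoate
Conditions: CH2Cl2, 0 °C → rt
Reagents that add atoms: none
Why: Wittig olefination with a stabilised ylide, which should give the E-enoate selectively and leave the silyl alkyne untouched.

Step 5
Reactants: 11 tert-butyl (E)-5-(trimethylsilyl)pent-2-en-4-ynoate
Product: 12 tert-butyl (E)-pent-2-en-4-ynoate
Conditions: K2CO3 (0.1 equiv), MeOH–THF, 0 °C, short reaction time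
Reagents that add atoms: none
Why: Base-catalysed methanolysis of the alkynyl C–Si bond (protodesilylation), fast enough at 0 °C that the tert-butyl ester and the enoate should survive.

Step 6
Reactants: 13 2,2-dimethoxyacetaldehyde
Product: 14 1,1-dibromo-3,3-dimethoxyprop-1-ene
Conditions: CBr4 (2 equiv), PPh3 (4 equiv), Et3N (1 equiv), CH2Cl2, 0 °C
Reagents that add atoms: carbon tetrabromide, BrC(Br)(Br)Br
Why: Dibromoolefination (first stage of the Corey–Fuchs reaction): the ylide made from CBr4 and PPh3 should convert the aldehyde into the 1,1-dibromoalkene while Et3N keeps the medium non-acidic for the acetal.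

Step 7
Reactants: 14 1,1-dibromo-3,3-dimethoxyprop-1-ene; 12 tert-butyl (E)-pent-2-en-4-ynoate
Product: 15 tert-butyl (2E,6Z)-6-bromo-8,8-dimethoxyocta-2,6-dien-4-ynoate
Conditions: Pd(PPh3)4 (5 mol %), CuI (10 mol %), i-Pr2NH (2 equiv), toluene, rt
Reagents that add atoms: none
Why: Sonogashira coupling of a 1,1-dibromoalkene: oxidative addition should occur at the less hindered C–Br bond trans to the acetal-bearing substituent, so the alkyne enters trans to CH(OMe)2 and the remaining bromide is cis to it (6Z).

Step 8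
Reactants: 15 tert-butyl (2E,6Z)-6-bromo-8,8-dimethoxyocta-2,6-dien-4-ynoate; 16 (tributylstannyl)methanol
Product: 17 tert-butyl (2E,6Z)-6-(hydroxymethyl)-8,8-dimethoxyocta-2,6-dien-4-ynoate
Conditions: Pd(PPh3)4 (8 mol %), 1,4-dioxane, 90 °C
Reagents that add atoms: none
Why: Stille coupling (hydroxymethylation) with retention of alkene geometry, which should place the future C8a carbon cis to the future C6 carbon.

Step 9
Reactants: 17 tert-butyl (2E,6Z)-6-(hydroxymethyl)-8,8-dimethoxyocta-2,6-dien-4-ynoate
Product: 18 tert-butyl (2E,6Z)-6-formyl-8,8-dimethoxyocta-2,6-dien-4-ynoate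
Conditions: activated MnO2 (excess), CH2Cl2, rt
Reagents that add atoms: none
Why: MnO2 oxidation of a primary allylic alcohol to the enal under neutral conditions that should leave the acetal, the ester and the alkene geometry intact.

Step 10
Reactants: 18 tert-butyl (2E,6Z)-6-formyl-8,8-dimethoxyocta-2,6-dien-4-ynoate; 19 nitromethane
Product: 22 tert-butyl (2E,6E)-8,8-dimethoxy-6-[(E)-2-nitroethenyl]octa-2,6-dien-4-ynoate, via nitro alcohol 20 (not isolated), via mesylate 21 (not isolated)
Conditions: 19 (10 equiv), 1,1,3,3-tetramethylguanidine (10 mol %), THF, 0 °C; then MsCl (1.5 equiv), Et3N (3 equiv), CH2Cl2, −20 → 0 °C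
Reagents that add atoms: none
Why: Henry reaction followed by dehydration: nitromethane should add 1,2 to the aldehyde, and nitro alcohol 20 is eliminated through its mesylate 21 (E1cB) to the E-nitroalkene, the trisubstituted alkene keeping its geometry.

Step 11
Reactants: 22 tert-butyl (2E,6E)-8,8-dimethoxy-6-[(E)-2-nitroethenyl]octa-2,6-dien-4-ynoate
Product: 23 tert-butyl (2E,6E)-6-[(E)-2-nitroethenyl]-8-oxoocta-2,6-dien-4-ynoate
Conditions: 1 M aq. HCl, acetone, 0 °C → rt; used at once
Reagents that add atoms: water, O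
Why: Acid-catalysed hydrolysis of the allylic dimethyl acetal, which should unmask the aldehyde (future C6) cis to the nitrovinyl group while nitroalkene and tert-butyl ester tolerate dilute acid.

Step 12
Reactants: 8 (2S,4S)-4-methylhexan-2-yl 3-oxobutanoate; 23 tert-butyl (2E,6E)-6-[(E)-2-nitroethenyl]-8-oxoocta-2,6-dien-4-ynoate
Product: 25 (2S,4S)-4-methylhexan-2-yl (1R,2R,6R)-5-[(3E)-5-tert-butoxy-5-oxopent-3-en-1-yn-1-yl]-2-hydroxy-2-methyl-6-(nitromethyl)-3-oxocyclohex-4-ene-1-carboxylate, via Michael adduct 24 (not isolated)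
Conditions: 8 (1.2 equiv), 1-[3,5-bis(trifluoromethyl)phenyl]-3-[(1R,2R)-2-(dimethylamino)cyclohexyl]thiourea (10 mol %), toluene, −20 °C; then, in the same flask, 2-(pentafluorophenyl)-6,7-dihydro-5H-pyrrolo[2,1-c][1,2,4]triazol-2-ium tetrafluoroborate (20 mol %), NaOAc (20 mol %), CHCl3, 0 °C → rt
Reagents that add atoms: none
Why: The amine–thiourea catalyst should add the enol of 8 through its α-carbon (future C8) to the nitroalkene β-carbon of 23 (future C8a), giving 24, in which the acidic C8–H keeps both C8 epimers in equilibrium; the triazolylidene then turns the enal carbon C6 into an acyl anion equivalent that adds to the methyl ketone (C7) in a crossed aldehyde–ketone benzoin reaction. The closest known reaction type is the one-pot organocatalytic Michael addition of a 1,3-dicarbonyl compound followed by carbene-catalysed intramolecular crossed benzoin closure. The only ring closed is the carbocycle, by 6-exo-trig attack of C6 on the C7 carbonyl. C8a is set by the chiral thiourea in the addition step; C7 and C8 are then set under its control through a half-chair in which nitromethyl and ester are trans and pseudo-equatorial, the methyl is pseudo-equatorial and the forming alkoxide is pseudo-axial and hydrogen-bonded to the ester, so the labile C8 epimers should funnel into the (7R,8R) arrangement. The step needs attack at the nitroalkene and not at the aldehyde, alkyne or acrylate, which the much higher electrophilicity of the nitroalkene secures, and acyl anion instead of homoenolate reactivity at C6, which the fully substituted β-carbon (C4a), the electron-poor N-aryl triazolium and the weak acetate base favour; the cis geometry of C4a=C5 built in steps 7 and 8 holds C6 next to C8a so that the six-membered closure can reach the ketone.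

Step 13
Reactants: 25 (2S,4S)-4-methylhexan-2-yl (1R,2R,6R)-5-[(3E)-5-tert-butoxy-5-oxopent-3-en-1-yn-1-yl]-2-hydroxy-2-methyl-6-(nitromethyl)-3-oxocyclohex-4-ene-1-carboxylate
Product: 28 (2S,4S)-4-methylhexan-2-yl (1R,2R)-5-[(3E)-5-tert-butoxy-5-oxopent-3-en-1-yn-1-yl]-6-formyl-2-hydroxy-2-methyl-3-oxocyclohex-4-ene-1-carboxylate (C6 epimers, in equilibrium with the hydroxymethylidene enol), via nitronate salt 26 (not isolated), via imine 27 (not isolated)
Conditions: DBU (1.05 equiv), THF, 0 °C; then aq. TiCl3 (5 equiv), NH4OAc buffer (pH 5–6), THF–H2O, 0 °C → rt; crude product taken on directly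
Reagents that add atoms: water, O
Why: Nef reaction in its reductive titanium trichloride variant: nitronate 26 should be reduced to imine 27, which hydrolyses at pH 5–6 to the aldehyde, so that neither strong acid nor excess base reaches the β-hydroxy ester; the formyl-bearing carbon becomes epimerisable, which is of no consequence.

Step 14
Reactants: 28 (2S,4S)-4-methylhexan-2-yl (1R,2R)-5-[(3E)-5-tert-butoxy-5-oxopent-3-en-1-yn-1-yl]-6-formyl-2-hydroxy-2-methyl-3-oxocyclohex-4-ene-1-carboxylate
Product: 29 (2S,4S)-4-methylhexan-2-yl (7R,8R)-3-[(E)-3-tert-butoxy-3-oxoprop-1-en-1-yl]-7-hydroxy-7-methyl-6-oxo-7,8-dihydro-6H-isochromene-8-carboxylate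
Conditions: Ph3PAuNTf2 (5 mol %), CH2Cl2, 0 °C → rt
Reagents that add atoms: none
Why: Gold-catalysed cycloisomerisation of an alkynyl aldehyde: the oxygen of the enolised formyl group should attack the activated alkyne in a 6-endo-dig closure at the carbon remote from the ring, and protodeauration gives the 4H-pyran-4-ylidene ketone, erasing the temporary stereocentre at C8a as it becomes sp2.

Step 15
Reactants: 29 (2S,4S)-4-methylhexan-2-yl (7R,8R)-3-[(E)-3-tert-butoxy-3-oxoprop-1-en-1-yl]-7-hydroxy-7-methyl-6-oxo-7,8-dihydro-6H-isochromene-8-carboxylate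
Product: 30 (E)-3-[(7R,8R)-7-hydroxy-7-methyl-8-{[(2S,4S)-4-methylhexan-2-yl]oxycarbonyl}-6-oxo-7,8-dihydro-6H-isochromen-3-yl]prop-2-enoic acid
Conditions: TFA–CH2Cl2 (1:4), 0 °C; evaporation without aqueous base
Reagents that add atoms: none
Why: Acidolysis of the tert-butyl ester (loss of isobutene), which should spare the secondary alkyl ester, the tertiary alcohol next to the ketone and the vinylogous ester core at 0 °C.

**Compound list**

1 | (S)-1-bromo-2-methylbutane | CC[C@H](C)CBr | starting material
2 | acetaldehyde | CC=O | starting material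
3 | (S)-2-methylbutylmagnesium bromide | CC[C@H](C)C[Mg]Br | intermediate
4 | (4S)-4-methylhexan-2-ol, both C2 epimers | CC[C@H](C)CC(C)O | intermediate
5 | (2S,4S)-4-methylhexan-2-ol | CC[C@H](C)C[C@H](C)O | intermediate
6 | 2,2,6-trimethyl-4H-1,3-dioxin-4-one | CC1=CC(=O)OC(C)(C)O1 | starting material
7 | acetylketene | CC(=O)C=C=O | intermediate
8 | (2S,4S)-4-methylhexan-2-yl 3-oxobutanoate | CC[C@H](C)C[C@H](C)OC(=O)CC(C)=O | intermediate
9 | 3-(trimethylsilyl)prop-2-ynal | C[Si](C)(C)C#CC=O | starting material
10 | tert-butyl 2-(triphenyl-λ5-phosphanylidene)acetate | CC(C)(C)OC(=O)C=P(c1ccccc1)(c1ccccc1)c1ccccc1 | starting material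
11 | tert-butyl (E)-5-(trimethylsilyl)pent-2-en-4-ynoate | CC(C)(C)OC(=O)/C=C/C#C[Si](C)(C)C | intermediate
12 | tert-butyl (E)-pent-2-en-4-ynoate | CC(C)(C)OC(=O)/C=C/C#C | intermediate
13 | 2,2-dimethoxyacetaldehyde | COC(OC)C=O | starting material
14 | 1,1-dibromo-3,3-dimethoxyprop-1-ene | COC(OC)C=C(Br)Br | intermediate
15 | tert-butyl (2E,6Z)-6-bromo-8,8-dimethoxyocta-2,6-dien-4-ynoate | CC(C)(C)OC(=O)/C=C/C#C/C(Br)=C/C(OC)OC | intermediate
16 | (tributylstannyl)methanol | CCCC[Sn](CCCC)(CCCC)CO | starting material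
17 | tert-butyl (2E,6Z)-6-(hydroxymethyl)-8,8-dimethoxyocta-2,6-dien-4-ynoate | CC(C)(C)OC(=O)/C=C/C#C/C(CO)=C/C(OC)OC | intermediate
18 | tert-butyl (2E,6Z)-6-formyl-8,8-dimethoxyocta-2,6-dien-4-ynoate | CC(C)(C)OC(=O)/C=C/C#C/C(C=O)=C/C(OC)OC | intermediate
19 | nitromethane | C[N+](=O)[O-] | starting material
20 | tert-butyl (2E,6Z)-6-(1-hydroxy-2-nitroethyl)-8,8-dimethoxyocta-2,6-dien-4-ynoate (carbinol epimers) | CC(C)(C)OC(=O)/C=C/C#C/C(C(O)C[N+](=O)[O-])=C/C(OC)OC | intermediate
21 | tert-butyl (2E,6Z)-8,8-dimethoxy-6-[1-(methanesulfonyloxy)-2-nitroethyl]octa-2,6-dien-4-ynoate | CC(C)(C)OC(=O)/C=C/C#C/C(C(OS(C)(=O)=O)C[N+](=O)[O-])=C/C(OC)OC | intermediate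
22 | tert-butyl (2E,6E)-8,8-dimethoxy-6-[(E)-2-nitroethenyl]octa-2,6-dien-4-ynoate | CC(C)(C)OC(=O)/C=C/C#C/C(/C=C/[N+](=O)[O-])=C/C(OC)OC | intermediate
23 | tert-butyl (2E,6E)-6-[(E)-2-nitroethenyl]-8-oxoocta-2,6-dien-4-ynoate | CC(C)(C)OC(=O)/C=C/C#C/C(/C=C/[N+](=O)[O-])=C/C=O | intermediate
24 | (2S,4S)-4-methylhexan-2-yl (3R,4E)-2-acetyl-4-[(3E)-5-tert-butoxy-5-oxopent-3-en-1-yn-1-yl]-3-(nitromethyl)-6-oxohex-4-enoate, C2 epimers | CC[C@H](C)C[C@H](C)OC(=O)C(C(C)=O)[C@@H](C[N+](=O)[O-])/C(C#C/C=C/C(=O)OC(C)(C)C)=C\C=O | intermediate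
25 | (2S,4S)-4-methylhexan-2-yl (1R,2R,6R)-5-[(3E)-5-tert-butoxy-5-oxopent-3-en-1-yn-1-yl]-2-hydroxy-2-methyl-6-(nitromethyl)-3-oxocyclohex-4-ene-1-carboxylate | CC[C@H](C)C[C@H](C)OC(=O)[C@@H]1[C@@H](C[N+](=O)[O-])C(C#C/C=C/C(=O)OC(C)(C)C)=CC(=O)[C@]1(C)O | intermediate
26 | 1,8-diazabicyclo[5.4.0]undec-7-enium nitronate of 25 | CC[C@H](C)C[C@H](C)OC(=O)[C@@H]1[C@@H](C=[N+]([O-])[O-])C(C#C/C=C/C(=O)OC(C)(C)C)=CC(=O)[C@]1(C)O.C1CCC2=[NH+]CCCN2CC1 | intermediate
27 | (2S,4S)-4-methylhexan-2-yl (1R,2R)-5-[(3E)-5-tert-butoxy-5-oxopent-3-en-1-yn-1-yl]-2-hydroxy-6-(iminomethyl)-2-methyl-3-oxocyclohex-4-ene-1-carboxylate | CC[C@H](C)C[C@H](C)OC(=O)[C@@H]1C(C=N)C(C#C/C=C/C(=O)OC(C)(C)C)=CC(=O)[C@]1(C)O | intermediate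
28 | (2S,4S)-4-methylhexan-2-yl (1R,2R)-5-[(3E)-5-tert-butoxy-5-oxopent-3-en-1-yn-1-yl]-6-formyl-2-hydroxy-2-methyl-3-oxocyclohex-4-ene-1-carboxylate | CC[C@H](C)C[C@H](C)OC(=O)[C@@H]1C(C=O)C(C#C/C=C/C(=O)OC(C)(C)C)=CC(=O)[C@]1(C)O | intermediate
29 | (2S,4S)-4-methylhexan-2-yl (7R,8R)-3-[(E)-3-tert-butoxy-3-oxoprop-1-en-1-yl]-7-hydroxy-7-methyl-6-oxo-7,8-dihydro-6H-isochromene-8-carboxylate | CC[C@H](C)C[C@H](C)OC(=O)[C@@H]1C2=COC(/C=C/C(=O)OC(C)(C)C)=CC2=CC(=O)[C@]1(C)O | intermediate
30 | (E)-3-[(7R,8R)-7-hydroxy-7-methyl-8-{[(2S,4S)-4-methylhexan-2-yl]oxycarbonyl}-6-oxo-7,8-dihydro-6H-isochromen-3-yl]prop-2-enoic acid | CC[C@H](C)C[C@H](C)OC(=O)[C@@H]1C2=COC(/C=C/C(=O)O)=CC2=CC(=O)[C@]1(C)O | target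

**Step count**

Total: 15 steps. Longest linear sequence: 11 steps (steps 4, 5 and 7 to 15, from 9).

**Steps most likely to fail**

Step 12. What may go wrong is diversion during the base-catalysed addition stage: the nitronate or the keto ester enolate of 24 can close a five-membered ring onto the neighbouring free aldehyde (Henry or aldol closure), or the triply electrophilic nitro dienal can oligomerise, before the carbene is present. The fallback keeps the aldehyde masked during the conjugate addition. It sets out from 22 and 8: the same thiourea-catalysed Michael addition is run on the acetal and should give (2S,4S)-4-methylhexan-2-yl (3R,4E)-2-acetyl-4-[(3E)-5-tert-butoxy-5-oxopent-3-en-1-yn-1-yl]-6,6-dimethoxy-3-(nitromethyl)hex-4-enoate F1, in which no carbonyl electrophile is within reach of the nitronate. Hydrolysis of the allylic acetal (1 M aq. HCl, acetone, 0 °C) then gives 24 as an isolated compound, which is closed with the triazolium salt and NaOAc in a separate operation. The sequence comes back to the route at 25.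

Step 13. What may go wrong is over-reduction of the enone–enyne chromophore or of the α-ketol by the low-valent titanium reagent, or stalling at the oxime or imine stage in the buffered medium. The fallback is a redox-neutral, two-stage unmasking through the oxime. It sets out from 25: O-benzylation of the nitronate and fragmentation with loss of benzaldehyde (BnBr, KOH (1.05 equiv), n-Bu4NI (cat.), THF, 0 °C → rt) should give (2S,4S)-4-methylhexan-2-yl (1R,2R,6R)-5-[(3E)-5-tert-butoxy-5-oxopent-3-en-1-yn-1-yl]-2-hydroxy-6-[(hydroxyimino)methyl]-2-methyl-3-oxocyclohex-4-ene-1-carboxylate F2. Oxime exchange with aqueous glyoxylic acid (AcOH, rt) then liberates the aldehyde and comes back to the route at 28.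

Step 14. What may go wrong is attack of the enol oxygen on the nearer alkyne carbon (5-exo closure to an alkylidene furan), or loss of water with aromatisation of the carbocycle at the Lewis-acidic metal. The fallback is iodonium-induced cyclisation followed by reductive removal of iodine. It sets out from 28: I2 and NaHCO3 in MeCN at 0 °C should give, by 6-endo iodocyclisation, (2S,4S)-4-methylhexan-2-yl (7R,8R)-3-[(E)-3-tert-butoxy-3-oxoprop-1-en-1-yl]-7-hydroxy-4-iodo-7-methyl-6-oxo-7,8-dihydro-6H-isochromene-8-carboxylate F3. Hydrodeiodination with Pd(PPh3)4, HCO2H and Et3N in DMF at rt then comes back to the route at 29.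

Further compounds
F1 | step 12 | (2S,4S)-4-methylhexan-2-yl (3R,4E)-2-acetyl-4-[(3E)-5-tert-butoxy-5-oxopent-3-en-1-yn-1-yl]-6,6-dimethoxy-3-(nitromethyl)hex-4-enoate | CC[C@H](C)C[C@H](C)OC(=O)C(C(C)=O)[C@@H](C[N+](=O)[O-])/C(C#C/C=C/C(=O)OC(C)(C)C)=C\C(OC)OC
F2 | step 13 | (2S,4S)-4-methylhexan-2-yl (1R,2R,6R)-5-[(3E)-5-tert-butoxy-5-oxopent-3-en-1-yn-1-yl]-2-hydroxy-6-[(hydroxyimino)methyl]-2-methyl-3-oxocyclohex-4-ene-1-carboxylate | CC[C@H](C)C[C@H](C)OC(=O)[C@@H]1[C@@H](C=NO)C(C#C/C=C/C(=O)OC(C)(C)C)=CC(=O)[C@]1(C)O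
F3 | step 14 | (2S,4S)-4-methylhexan-2-yl (7R,8R)-3-[(E)-3-tert-butoxy-3-oxoprop-1-en-1-yl]-7-hydroxy-4-iodo-7-methyl-6-oxo-7,8-dihydro-6H-isochromene-8-carboxylate | CC[C@H](C)C[C@H](C)OC(=O)[C@@H]1C2=COC(/C=C/C(=O)OC(C)(C)C)=C(I)C2=CC(=O)[C@]1(C)O
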